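**Retrosynthetic overview**

1. Target 14 is numbered as a bicyclo[3.2.1]octan-8-one (C1 = OMe bridgehead, C2 = CHOH, C3 = CHOMe, C5 = allyl bridgehead, C6 = CHMe, C7 = CH-aryl) and is cut at C6–C7, C5–allyl and C1–C2, giving acyclic dienone aldehyde 9 and allyltrimethylsilane 10.
2. Forward, in one flask: a Nazarov 4π closure makes the five-membered ring first (C6–C7), allylsilane capture of the oxyallyl cation builds quaternary C5, and the resulting enolate closes the six-membered ring second by aldol addition (C1–C2).
3. 9 comes from Baylis–Hillman acetate 7 and methoxyacetaldehyde 8 by an enamine-catalysed SN2′ alkylation that sets the C3 stereocentre.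
4. 7 is built from 3,4,5-trimethoxybenzaldehyde 1, methoxyacetone 2, formaldehyde and acetaldehyde 5 (Claisen–Schmidt, methylenation, one-pot Morita–Baylis–Hillman/acetylation).

Assumption: methoxyacetaldehyde 8 is bought as such and dried before use, and the carbinol centre of 6 and 7 is left racemic because step 4 destroys it.

**Route**

Step 1
Reactants: 1 3,4,5-trimethoxybenzaldehyde; 2 methoxyacetone
Product: 3 (3Z)-3-methoxy-4-(3,4,5-trimethoxyphenyl)but-3-en-2-one
Conditions: twofold excess of 2, NaOH (10% aq), MeOH, 0 °C → rt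
Reagents that add atoms: none
Why: Claisen–Schmidt (crossed aldol) condensation at the more acidic methoxy-substituted methylene of 2, with E1cB dehydration giving the conjugated Z enol ether (aryl trans to acetyl).

Step 2
Reactants: 3 (3Z)-3-methoxy-4-(3,4,5-trimethoxyphenyl)but-3-en-2-one
Product: 4 (4Z)-4-methoxy-5-(3,4,5-trimethoxyphenyl)penta-1,4-dien-3-one
Conditions: (CH2O)n (3 equiv), iPr2NH2+ CF3CO2− (1 equiv), CF3CO2H (0.1 equiv), THF, reflux
Reagents that add atoms: formaldehyde (used as paraformaldehyde), C=O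
Why: Mannich-type α-methylenation of a methyl ketone, which can only occur at the methyl group because it is the sole enolisable position of 3.

Step 3
Reactants: 4 (4Z)-4-methoxy-5-(3,4,5-trimethoxyphenyl)penta-1,4-dien-3-one; 5 acetaldehyde
Product: 7 rac-(5Z)-5-methoxy-3-methylidene-4-oxo-6-(3,4,5-trimethoxyphenyl)hex-5-en-2-yl acetate, via allylic alcohol 6 (not isolated)
Conditions: 1,4-diazabicyclo[2.2.2]octane (20 mol %), fivefold excess of 5, THF, 0 °C → rt; evaporate volatiles; then Ac2O (1.5 equiv), pyridine, 4-(dimethylamino)pyridine (5 mol %), CH2Cl2, 0 °C; dilute acid wash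
Reagents that add atoms: acetic anhydride, CC(=O)OC(C)=O
Why: Morita–Baylis–Hillman reaction in which the amine adds only to the unsubstituted vinyl terminus (the methoxystyryl enone is trisubstituted and electron-rich), followed in the same flask by routine O-acetylation, which traps the reversibly formed alcohol 6 as the leaving group for the SN2′ step; the new carbinol centre may stay racemic because it is removed in step 4.

Step 4
Reactants: 7 rac-(5Z)-5-methoxy-3-methylidene-4-oxo-6-(3,4,5-trimethoxyphenyl)hex-5-en-2-yl acetate; 8 methoxyacetaldehyde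
Product: 9 (2S,4E,6Z)-4-ethylidene-2,6-dimethoxy-5-oxo-7-(3,4,5-trimethoxyphenyl)hept-6-enal
Conditions: threefold excess of 8, (R)-2-[diphenyl(trimethylsilyloxy)methyl]pyrrolidine (10 mol %), CHCl3, 0 °C
Reagents that add atoms: none
Why: Enamine-catalysed SN2′ allylic alkylation of a Baylis–Hillman acetate (Michael addition to the methylene terminus, then E1cB loss of acetate), in which the diphenyl(silyloxy)methyl group blocks one face of the E-enamine and sets the (S)-methoxy carbon (C3 of the target), while the elimination gives the E-ethylidene with methyl trans to the ketone.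

Step 5
Reactants: 9 (2S,4E,6Z)-4-ethylidene-2,6-dimethoxy-5-oxo-7-(3,4,5-trimethoxyphenyl)hept-6-enal; 10 allyltrimethylsilane
Product: 14 (1S,2S,3S,5R,6R,7S)-2-hydroxy-1,3-dimethoxy-6-methyl-5-(prop-2-en-1-yl)-7-(3,4,5-trimethoxyphenyl)bicyclo[3.2.1]octan-8-one, via oxyallyl cation 11 (not isolated), via silyl enol ether 12 (not isolated), via silyl ether 13 (not isolated)
Conditions: threefold excess of 10, Sc(OSO2CF3)3 (10 mol %), the appropriate enantiomer of 2,6-bis(4-phenyl-4,5-dihydro-1,3-oxazol-2-yl)pyridine (12 mol %), 4 Å molecular sieves, CH2Cl2, −20 °C → rt; then 1 M HCl, THF, 0 °C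
Reagents that add atoms: none
Why: Proposed new method: the chiral Sc(OSO2CF3)3–ligand chelate of the α-methoxy ketone triggers a torquoselective conrotatory 4π (Nazarov) closure of the (4E,6Z)-dienone, which forms C6–C7 with methyl and aryl trans and fixes their absolute configuration; the soft allylsilane then attacks cation 11 at the terminus remote from the methoxy group (the vinylogous position, as in cycloadditions of alkoxy-substituted oxyallyl cations) and anti to the neighbouring methyl, creating quaternary C5; the catalyst-bound enolate of 12 then closes the second ring by aldol addition to the chelated α-methoxy aldehyde on the face trans to the aryl group, through a closed chair-like transition state with the C3 methoxy equatorial and the aldehyde oxygen next to the enolate oxygen, which sets C1 and the axial C2 hydroxyl; the closest known reaction types are the interrupted Nazarov reaction with allylsilanes (Hosomi–Sakurai-type capture), the asymmetric Nazarov cyclisation of 2-alkoxy dienones with Sc(OSO2CF3)3–bis(oxazolinyl)pyridine catalysts, and Lewis-acid-catalysed Mukaiyama aldol ring closure.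

**Compound list**

1 | 3,4,5-trimethoxybenzaldehyde | COc1cc(C=O)cc(OC)c1OC | starting material
2 | methoxyacetone (1-methoxypropan-2-one) | COCC(C)=O | starting material
3 | (3Z)-3-methoxy-4-(3,4,5-trimethoxyphenyl)but-3-en-2-one | COc1cc(/C=C(\OC)C(C)=O)cc(OC)c1OC | intermediate
4 | (4Z)-4-methoxy-5-(3,4,5-trimethoxyphenyl)penta-1,4-dien-3-one | COc1cc(/C=C(\OC)C(=O)C=C)cc(OC)c1OC | intermediate
5 | acetaldehyde | CC=O | starting material
6 | allylic alcohol: rac-(1Z)-5-hydroxy-2-methoxy-4-methylidene-1-(3,4,5-trimethoxyphenyl)hex-1-en-3-one | COc1cc(/C=C(\OC)C(=O)C(=C)C(C)O)cc(OC)c1OC | intermediate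
7 | rac-(5Z)-5-methoxy-3-methylidene-4-oxo-6-(3,4,5-trimethoxyphenyl)hex-5-en-2-yl acetate | COc1cc(/C=C(\OC)C(=O)C(=C)C(C)OC(C)=O)cc(OC)c1OC | intermediate
8 | methoxyacetaldehyde | COCC=O | starting material
9 | (2S,4E,6Z)-4-ethylidene-2,6-dimethoxy-5-oxo-7-(3,4,5-trimethoxyphenyl)hept-6-enal | COc1cc(/C=C(\OC)C(=O)/C(=C/C)C[C@H](OC)C=O)cc(OC)c1OC | intermediate
10 | allyltrimethylsilane | C=CC[Si](C)(C)C | starting material
11 | oxyallyl cation, drawn as the zwitterion without the metal: (4S,5R)-1-[(2S)-2-methoxy-3-oxopropyl]-5-methyl-3-(methyloxoniumylidene)-4-(3,4,5-trimethoxyphenyl)cyclopent-1-en-2-olate | O=C[C@@H](OC)CC1=C([O-])C(=[O+]C)[C@H](c2cc(OC)c(OC)c(OC)c2)[C@H]1C | intermediate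
12 | silyl enol ether: (2S)-2-methoxy-3-[(1R,4S,5R)-3-methoxy-5-methyl-1-(prop-2-en-1-yl)-4-(3,4,5-trimethoxyphenyl)-2-(trimethylsilyloxy)cyclopent-2-en-1-yl]propanal | C=CC[C@]1(C[C@H](OC)C=O)C(O[Si](C)(C)C)=C(OC)[C@H](c2cc(OC)c(OC)c(OC)c2)[C@H]1C | intermediate
13 | silyl ether: (1S,2S,3S,5R,6R,7S)-1,3-dimethoxy-6-methyl-5-(prop-2-en-1-yl)-7-(3,4,5-trimethoxyphenyl)-2-(trimethylsilyloxy)bicyclo[3.2.1]octan-8-one | C=CC[C@]12C[C@H](OC)[C@H](O[Si](C)(C)C)[C@](OC)(C1=O)[C@H](c1cc(OC)c(OC)c(OC)c1)[C@H]2C | intermediate
14 | (1S,2S,3S,5R,6R,7S)-2-hydroxy-1,3-dimethoxy-6-methyl-5-(prop-2-en-1-yl)-7-(3,4,5-trimethoxyphenyl)bicyclo[3.2.1]octan-8-one | C=CC[C@]12C[C@H](OC)[C@H](O)[C@](OC)(C1=O)[C@H](c1cc(OC)c(OC)c(OC)c1)[C@H]2C | target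

**Totals**

Total steps: 5. Longest linear sequence: 5 steps (1 → 3 → 4 → 7 → 9 → 14).

**Steps most likely to fail**

Step 5. The risks are:
- 10 may add to the free aldehyde before ring closure.
- The cation may simply lose a proton (ordinary Nazarov product).
- The allyl group may enter at the methoxy-bearing terminus.
- The aldol may give the C2 epimer.
- The sense of conrotation is empirical; the first run shows which ligand enantiomer furnishes 14, and that one is used.

Fallback, setting out from 7 and returning at 14: the chain terminus is carried as an ester and the second ring is closed separately. Compound 7 is alkylated SN2′ with methyl methoxyacetate deprotonated by LiN(SiMe3)2 (THF, −78 °C) to give methyl ester F1, racemic at its methoxy carbon. The same Sc(OSO2CF3)3–ligand treatment with 10, now without a competing aldehyde, gives silyl enol ether F2, which work-up hydrolyses to keto ester F3. LiN(SiMe3)2 then closes the six-membered ring by an intramolecular Claisen (Dieckmann-type) condensation to dione F4, whose methoxy-bearing C3 equilibrates under the basic conditions to the equatorial epimer. LiBH(sec-Bu)3 (THF, −78 °C) reduces the less hindered C2 ketone from the equatorial direction and gives the axial alcohol 14.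

Step 4. The 1,1-disubstituted enone may be a sluggish acceptor for the hindered enamine, the ee at the epimerisable α-methoxy aldehyde may be low, and 8 may self-condense.

Fallback, setting out from 8 (coupled again with 7) and returning at 9: the stereocentre is set with a stoichiometric auxiliary. Compound 8 is condensed with 1-amino-2-(methoxymethyl)pyrrolidine (of the hand that gives the S aldehyde) to hydrazone F5. Its aza-enolate (LiN(iPr)2, THF, −78 °C) is alkylated SN2′ with 7 to give alkylated hydrazone F6. Aqueous oxalic acid then releases 9.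

Step 3. Divinyl ketone 4 may oligomerise or dimerise under amine catalysis faster than it adds to acetaldehyde, and residual amine may shift the acetate of 7 to the primary allylic position during the acetylation stage.

Fallback, setting out from 3 and returning at 7 (steps 2 and 3 are both bypassed): the order of bond formation is inverted. Methyl ketone 3 is deprotonated with LiN(SiMe3)2 (THF, −78 °C) and added to 5 in a directed aldol reaction to give β-hydroxy ketone F7. The methylene group is then introduced at the activated CH2 with (CH2O)n and iPr2NH2+ CF3CO2− (THF, reflux), which gives 6, here isolated. Acetylation with Ac2O, pyridine and 4-(dimethylamino)pyridine (CH2Cl2, 0 °C) gives 7.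

**Further compounds**

F1 | step 5 | methyl (4E,6Z)-4-ethylidene-2,6-dimethoxy-5-oxo-7-(3,4,5-trimethoxyphenyl)hept-6-enoate (racemic) | COc1cc(/C=C(\OC)C(=O)/C(=C/C)CC(OC)C(=O)OC)cc(OC)c1OC
F2 | step 5 | methyl 2-methoxy-3-[(1R,4S,5R)-3-methoxy-5-methyl-1-(prop-2-en-1-yl)-4-(3,4,5-trimethoxyphenyl)-2-(trimethylsilyloxy)cyclopent-2-en-1-yl]propanoate | C=CC[C@]1(CC(OC)C(=O)OC)C(O[Si](C)(C)C)=C(OC)[C@H](c2cc(OC)c(OC)c(OC)c2)[C@H]1C
F3 | step 5 | methyl 2-methoxy-3-[(1R,4S,5R)-3-methoxy-5-methyl-2-oxo-1-(prop-2-en-1-yl)-4-(3,4,5-trimethoxyphenyl)cyclopentyl]propanoate (epimers at both methoxy carbons) | C=CC[C@]1(CC(OC)C(=O)OC)C(=O)C(OC)[C@H](c2cc(OC)c(OC)c(OC)c2)[C@H]1C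
F4 | step 5 | (1R,3S,5R,6R,7S)-1,3-dimethoxy-6-methyl-5-(prop-2-en-1-yl)-7-(3,4,5-trimethoxyphenyl)bicyclo[3.2.1]octane-2,8-dione | C=CC[C@]12C[C@H](OC)C(=O)[C@](OC)(C1=O)[C@H](c1cc(OC)c(OC)c(OC)c1)[C@H]2C
F5 | step 4 | N-[(E)-2-methoxyethylidene]-2-(methoxymethyl)pyrrolidin-1-amine (one enantiomer; auxiliary stereochemistry not shown here or in F6) | COC/C=N/N1CCCC1COC
F6 | step 4 | N-[(1E,2S,4E,6Z)-4-ethylidene-2,6-dimethoxy-5-oxo-7-(3,4,5-trimethoxyphenyl)hept-6-en-1-ylidene]-2-(methoxymethyl)pyrrolidin-1-amine | COc1cc(/C=C(\OC)C(=O)/C(=C/C)C[C@H](OC)/C=N/N2CCCC2COC)cc(OC)c1OC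
F7 | step 3 | rac-(1Z)-5-hydroxy-2-methoxy-1-(3,4,5-trimethoxyphenyl)hex-1-en-3-one | COc1cc(/C=C(\OC)C(=O)CC(C)O)cc(OC)c1OC
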